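## Structural features

The target is an achiral depsidone: two benzene rings are joined twice on neighbouring carbons, by a diaryl ether oxygen and by an ester bridge, so that a seven-membered dioxepinone (ring C) lies between ring A and ring B. Ring A is hexasubstituted; its four oxygens sit in a 1,2,4,5 pattern (free hydroxyl, pyran oxygen, lactone oxygen, ether oxygen), and the two remaining, mutually para carbons carry a prenyl group and the vinyl carbon of a fused 2,2-dimethyl-2H-pyran. Ring B is a pentasubstituted resorcinol in which the ether oxygen, a prenyl group and the carboxyl carbon occupy three contiguous carbons, the two hydroxyls are meta to each other and the only ring hydrogen lies between them. There is no stereocentre, so no stereocentres stand next to each other and every selectivity question is one of regiochemistry. The fragile parts are the two prenyl groups that each sit ortho to a free phenol (acid closes them to chromans), the chromene double bond, the aryl ester of ring C (cleaved by base and nucleophiles), the para-dihydroxy ring A that appears once its oxygens are unmasked (air oxidation to a quinone) and the phloroglucinol-type acid of the open form (decarboxylation). The real difficulty is the ether oxygen, which has four ortho substituents, together with the need to tell four ring A oxygens apart. The key step uses the fact that the ring B sequence C(OAr)–C(prenyl)–C(O)–CH–C(OH)–C(CO2R) is exactly what a 3-oxy-2-alkyl-4-acyl cyclobutenone and an oxygen-substituted alkyne deliver, so ring B can be grown on the ether oxygen instead of being coupled to it. The para placement of the two ring A carbon substituents is used as well: a symmetric diprenyl quinone is desymmetrized by closing one prenyl group onto one carbonyl oxygen.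

## Logic of the disconnections

**36 to 35.** The acyl–oxygen bond of ring C is cut (carboxyl carbon of ring B to the ring A oxygen ortho to the ether oxygen). It is the one bond that can be closed last without any protecting group, because the ether bridge already holds the partners at the distance of a seven-membered ring. The gain is that every earlier intermediate is an open diaryl ether. The forward step must pick one of four free phenols and activate an electron-rich ortho-hydroxy acid under mild, non-acidic conditions.

**35 to 34 to 33.** No skeletal bond is cut. The O–Si bond on ring B, the O–alkyl bond of the ester and the two O–CH2 acetal bonds on ring A are restored. The acetals must come off while the carboxyl is still an ester, because acid would decarboxylate the free acid. Fluoride then frees acid and phenol together by attack at silicon, not at the doubly ortho-substituted acyl carbon. This demands an ester that is cleaved on its alkyl side, which fixes the choice of 19 and 21.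

**33 to 23 and 28 (key).** Two C–C bonds of ring B are cut: hydroxyl-bearing carbon to CH, and prenyl-bearing carbon to siloxy carbon. The aromatic ring B shrinks to a four-membered ring that already hangs on the ether oxygen, plus a two-carbon alkyne. One ring and two bonds are made in one step, and the crowded ether is never formed by coupling. The forward cascade must run without acid or base, tolerate the ester on the ring-opening carbon and deliver a single regiochemistry.

**23 to 17 and 21 (through 22).** Two bonds of the four-membered ring are cut: carbonyl carbon to prenyl-bearing carbon, and aryloxy carbon to ester-bearing carbon. The hindered C(sp2)–O bond becomes the C(sp)–O bond of an alkynyl ether. The forward step needs the ester-substituted ketene to react as a two-carbon partner with the alkyne polarity deciding the orientation.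

**21 to 20 to 18 and 19.** The acyl–Cl and acyl–O bonds are cut back to a cyclic malonate and an alcohol. The only demand is that the silylethyl ester survives acid chloride formation.

**17 to 15 and 2 (through 16).** The C(sp)–CH2 bond is cut. The forward step must alkylate a weakly nucleophilic alkynyl ether anion at the primary carbon of 2 without isomerizing the skipped enyne.

**15 to 12 and 13 (through 14).** The O–C(vinyl) bond is cut. The ether oxygen is joined to a small linear two-carbon electrophile instead of an aryl carbon, so the two ortho substituents of 12 do not matter. The forward step needs only one free phenol, which 12 has.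

**12 to 10 (through 11).** The pyran O–C(Me)2 bond is cut and a hydrogen returned to the benzylic carbon. This reveals a quinone in which both prenyl groups and both pairs of oxygens are equivalent. The forward isomerization decides in one step which para oxygen becomes the pyran oxygen and which the free phenol. It must stop after one ring closure, which it does because the ring is then aromatic.

**10 to 8 to 7 to 6.** The O–CH2 acetal bonds are cut, then the quinone is taken back to the tetramethoxyarene. Methyl is exchanged for methoxymethyl at the vinylogous ester stage because aryl methyl ethers could not be removed later next to prenyl groups and an aryl ester. The forward steps need an oxidation that spares the olefins and a hydrolysis run in base.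

**6 to 4 to 1 and 2 (through 5 and 3).** The two aryl–CH2 bonds are cut. Each ring hydrogen of 1 lies between two methoxy groups, so directed lithiation is unambiguous.

**28 to 24 and 25 (through 26 and 27).** The C–O and O–Si bonds are cut. The forward step needs oxygen transfer to an acetylide and silylation on oxygen.

## Other disconnections considered

**Alternative 1:** The cut is at the two bonds to the lactone carbonyl carbon, which would come from carbon monoxide. In the forward direction the iodo diaryl ether A2 (iodine on ring B ortho to the ether oxygen, free ring A hydroxyls) would undergo palladium-catalysed carbonylation, and the ring A hydroxyl ortho to the ether would capture the acyl group to give the bis-acetal depsidone A1.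
- In its favour: carboxyl carbon and ring C arrive in one step and no free ortho-hydroxy acid is ever handled. On this point it is better than the chosen three-step endgame.
- Against it: A2 already contains the ether with four ortho substituents, so the hardest bond would still have to be made by coupling two finished rings.
- Oxidative addition at a doubly ortho-substituted, electron-rich aryl iodide is slow, and a free para-dihydroxy ring A is exposed to divalent palladium.
- A1 still needs acid to remove two acetals from a molecule that by then has two ortho-prenyl phenols and the lactone.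
- Comparison: structurally it solves ring C only. Mechanistically it relies on a metal cycle that is sensitive to crowding, where the chosen plan uses a pericyclic cascade that is not. In step count it is equal or shorter after the ether stage, but it cannot be shorter overall once the ether synthesis is counted.

**Alternative 2:** The cut is at the ring B C–O ether bond and the adjacent ring B C–C(=O) bond. In the forward direction fluoride would convert the silyl triflate A5 into the aryne A6, and the phenoxide of the catechol monocarbamate A4 would add to it. The resulting aryl anion would take the neighbouring carbamoyl group, giving the amide A3 with the needed ring A hydroxyl set free.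
- In its favour: the crowded ether forms by addition to an aryne, which tolerates ortho substituents. Two bonds form in one operation, which equals the chosen key step. The route is more convergent than the chosen linear one, which is a point where it is better.
- Against it: A5 needs its own multistep synthesis, and A6 has a prenyl group beside the triple bond, which invites an intramolecular ene reaction.
- The carbamoyl group of A4 can migrate between the two catechol oxygens under the basic conditions, which would scramble which oxygen adds.
- A3 carries a tertiary amide between two ortho substituents. Turning it into the lactone needs forcing acid or strong activation, which the prenyl groups would not survive.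
- Comparison: the ether problem is answered about as well as in the chosen plan, but the carbonyl arrives in the wrong oxidation-state derivative for a mild ring closure. The chosen plan delivers a fluoride-cleavable ester instead.

**Alternative 3:** The cut is at one ring A C–C bond, between the carbon that becomes a hydroxyl carbon and the pyran ring carbon. In the forward direction the hydroxycyclobutenone A8, built from a squaric ester by two successive organometallic additions, would open thermally and close by 6π electrocyclization to the chroman hydroquinone A7.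
- In its favour: the hexasubstituted ring A arises with its oxygens differentiated and with regiochemistry set by the order of the additions. It avoids the symmetric quinone and the vinylogous acetal ester of the chosen ring A sequence, and for ring A alone it is equal or better in step count.
- Against it: it says nothing about ring B or the ether. The isopropyl ether of A7 would have to be cleaved by a Lewis acid in the presence of a prenyl group and then arylated, which brings back the four-ortho coupling problem.
- A7 is a chroman and needs dehydrogenation to the chromene next to a free hydroquinone.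
- The required placement of prenyl next to the carbinol carbon needs the less usual addition order with an acid-mediated transposition.
- Comparison: it is a ring A synthesis and is complementary to, not a substitute for, the benzannulation. It would not shorten the route to the whole molecule.

Key step: step 13

Remarks on the chemistry (assumptions):
- The target has no stereocentre; the sp3 centres of 23, 30 and 32 are racemic and disappear on aromatization.
- The cyclobutenone and the benzannulation product were re-derived bond by bond from the target; connectivity and regiochemistry are consistent and need no correction.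
- One design change is made to the cyclobutenone: the ester is carried as the 2-(trimethylsilyl)ethyl ester instead of the methyl ester. Fluoride then frees the crowded carboxyl by attack at silicon and removes the ring B silyl ether in the same step.
- (Triisopropylsiloxy)acetylene is treated as a compound that has to be made (step 12).
- Abbreviations: prenyl = 3-methylbut-2-en-1-yl; ArA = 5,8-bis(methoxymethoxy)-2,2-dimethyl-7-prenyl-2H-chromen-6-yl (ring A, bonded through C6).

## Route

Step 1
Reactants: 1 1,2,4,5-tetramethoxybenzene; 2 prenyl bromide (1-bromo-3-methylbut-2-ene)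
Product: 4 1,2,4,5-tetramethoxy-3-prenylbenzene, via aryllithium 3 (not isolated)
Conditions: n-BuLi (1.1 equiv), TMEDA, THF, 0 °C; then 2, −78 °C → rt
Reagents that add atoms: prenyl bromide (2), CC(C)=CCBr
Why: Directed ortho-lithiation between two methoxy groups followed by SN2 alkylation of the aryllithium at the primary allylic carbon; the two ring hydrogens of 1 are equivalent, so only one product can form.

Step 2
Reactants: 4 1,2,4,5-tetramethoxy-3-prenylbenzene; 2 prenyl bromide
Product: 6 1,2,4,5-tetramethoxy-3,6-diprenylbenzene, via aryllithium 5 (not isolated)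
Conditions: n-BuLi (1.2 equiv), TMEDA, THF, 0 °C; then 2, −78 °C → rt
Reagents that add atoms: prenyl bromide (2), CC(C)=CCBr
Why: Second directed ortho-lithiation at the last ring hydrogen, again flanked by two methoxy groups, and SN2 allylation; ring lithiation at this doubly activated site should outrun deprotonation of the benzylic allylic CH2.

Step 3
Reactants: 6 1,2,4,5-tetramethoxy-3,6-diprenylbenzene
Product: 7 2,5-dimethoxy-3,6-diprenylcyclohexa-2,5-diene-1,4-dione
Conditions: (NH4)2Ce(NO3)6 (2.5 equiv), MeCN–H2O, 0 °C, 15 min
Reagents that add atoms: water, O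
Why: Oxidative demethylation of a para-dimethoxyarene by tetravalent cerium, with water supplying the carbonyl oxygens; both para pairs of methoxy groups in 6 are equivalent, so one para-quinone results, and isolated trisubstituted olefins should survive the short cold oxidation as they do in prenylquinone chemistry.

Step 4
Reactants: 7 2,5-dimethoxy-3,6-diprenylcyclohexa-2,5-diene-1,4-dione
Product: 8 2,5-dihydroxy-3,6-diprenylcyclohexa-2,5-diene-1,4-dione
Conditions: NaOH (2 M aq., 4 equiv), EtOH, 50 °C, argon; then cold 1 M HCl
Reagents that add atoms: sodium hydroxide, [Na+].[OH-]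
Why: Addition–elimination hydrolysis of the two vinylogous ester methoxy groups by hydroxide, the usual way to 2,5-dihydroxy-3,6-dialkylbenzoquinones; base is used because acid would close the hydroxyquinone onto the prenyl group, and air is excluded to avoid oxidative ring contraction.

Step 5
Reactants: 8 2,5-dihydroxy-3,6-diprenylcyclohexa-2,5-diene-1,4-dione; 9 chloromethyl methyl ether
Product: 10 2,5-bis(methoxymethoxy)-3,6-diprenylcyclohexa-2,5-diene-1,4-dione
Conditions: 9 (2.5 equiv), i-Pr2NEt (3 equiv), CH2Cl2, 0 °C
Reagents that add atoms: chloromethyl methyl ether (9), COCCl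
Why: O-alkylation of a vinylogous carboxylic acid with a reactive chloromethyl ether, the same process as methoxymethyl ester formation; both ring carbons are blocked, so only oxygen can be alkylated, and the para-quinone bis-ether is the expected isomer.

Step 6
Reactants: 10 2,5-bis(methoxymethoxy)-3,6-diprenylcyclohexa-2,5-diene-1,4-dione
Product: 12 5,8-bis(methoxymethoxy)-2,2-dimethyl-7-prenyl-2H-chromen-6-ol, via quinone methide 11 (not isolated)
Conditions: Et3N (2 equiv), toluene, 80 °C, argon, dark
Reagents that add atoms: none
Why: Base-mediated tautomerization of a prenylquinone to an ortho-quinone methide and oxa-6π electrocyclization (the quinone-to-chromenol isomerization); the two prenyl groups are equivalent and only one can close because the ring then becomes aromatic, which leaves the para oxygen as the single free phenol.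

Step 7
Reactants: 12 5,8-bis(methoxymethoxy)-2,2-dimethyl-7-prenyl-2H-chromen-6-ol; 13 trichloroethylene
Product: 15 6-[(E)-1,2-dichloroethenyl]oxy-5,8-bis(methoxymethoxy)-2,2-dimethyl-7-prenyl-2H-chromene, via dichloroacetylene 14 (not isolated)
Conditions: 13 (1.5 equiv), K2CO3 (3 equiv), DMF, 70 °C, argon
Reagents that add atoms: trichloroethylene (13), ClC=C(Cl)Cl
Why: Base eliminates HCl from trichloroethylene and the phenoxide adds anti to the dichloroacetylene formed in solution, which sets the E geometry of the 1,2-dichlorovinyl ether; the electrophile is a small linear alkyne, so the two ortho substituents of the phenol should not block the reaction.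

Step 8
Reactants: 15 6-[(E)-1,2-dichloroethenyl]oxy-5,8-bis(methoxymethoxy)-2,2-dimethyl-7-prenyl-2H-chromene; 2 prenyl bromide
Product: 17 5,8-bis(methoxymethoxy)-2,2-dimethyl-6-[(5-methylhex-4-en-1-yn-1-yl)oxy]-7-prenyl-2H-chromene, via lithium alkynyl ether 16 (not isolated)
Conditions: n-BuLi (2.2 equiv), THF, −78 → −40 °C; then CuBr·SMe2 (10 mol %), DMPU, 2 (1.3 equiv), −40 → 0 °C
Reagents that add atoms: prenyl bromide (2), CC(C)=CCBr
Why: Dehydrochlorination and chlorine–lithium exchange turn the dichlorovinyl ether into the lithium alkynyl ether, and copper-catalysed SN2 allylation of this acetylide at the primary carbon of prenyl bromide gives the skipped enyne; the acetals and the chromene are inert to n-BuLi at these temperatures.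

Step 9
Reactants: 18 2,2-dimethyl-1,3-dioxane-4,6-dione (Meldrum's acid); 19 2-(trimethylsilyl)ethanol
Product: 20 3-oxo-3-[2-(trimethylsilyl)ethoxy]propanoic acid
Conditions: toluene, 100 °C, 4 h
Reagents that add atoms: 2-(trimethylsilyl)ethanol (19), C[Si](C)(C)CCO
Why: Alcoholysis of the cyclic acylal (acyl substitution with loss of acetone) gives the malonic half ester directly.

Step 10
Reactants: 20 3-oxo-3-[2-(trimethylsilyl)ethoxy]propanoic acid
Product: 21 2-(trimethylsilyl)ethyl 3-chloro-3-oxopropanoate
Conditions: (COCl)2 (1.2 equiv), DMF (cat.), CH2Cl2, 0 °C → rt; concentrated and used at once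
Reagents that add atoms: oxalyl chloride, ClC(=O)C(Cl)=O
Why: Acid chloride formation through the chloroiminium intermediate, standard for malonic half esters; the silylethyl ester should tolerate the brief exposure to dry HCl.

Step 11
Reactants: 17 5,8-bis(methoxymethoxy)-2,2-dimethyl-6-[(5-methylhex-4-en-1-yn-1-yl)oxy]-7-prenyl-2H-chromene; 21 2-(trimethylsilyl)ethyl 3-chloro-3-oxopropanoate
Product: 23 2-(trimethylsilyl)ethyl 2-(ArA-oxy)-4-oxo-3-prenylcyclobut-2-ene-1-carboxylate (racemic), via ketene 22 (not isolated)
Conditions: Et3N (2 equiv), CH2Cl2, −20 → 0 °C; 21 (1.5 equiv) added slowly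
Reagents that add atoms: none
Why: Dehydrochlorination gives the ester-substituted ketene, which undergoes the ketene–alkynyl ether [2+2] cycloaddition; the nucleophilic, prenyl-bearing carbon of the ynol ether bonds to the ketene carbonyl carbon, placing prenyl on C3, aryloxy on C2 and the ester on C1 of the cyclobutene carboxylate. Slow addition keeps the ketene concentration low against dimerization.

Step 12
Reactants: 24 acetylene; 25 triisopropylsilyl trifluoromethanesulfonate
Product: 28 (triisopropylsiloxy)acetylene, via lithium acetylide 26 (not isolated), via lithium ethynolate 27 (not isolated)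
Conditions: 24 (excess), n-BuLi (1.0 equiv), THF, −78 °C; t-BuOOLi (1.1 equiv, from t-BuOOH and LiN(SiMe3)2), −78 → −20 °C; then 25 (1.1 equiv), −78 → 0 °C
Reagents that add atoms: tert-butyl hydroperoxide, CC(C)(C)OO; triisopropylsilyl trifluoromethanesulfonate (25), CC(C)[Si](OS(=O)(=O)C(F)(F)F)(C(C)C)C(C)C
Why: Electrophilic oxygen transfer from the lithium peroxide to a lithium acetylide gives the ynolate, and the bulky silyl triflate silylates it on oxygen (small silyl groups go to carbon); this is the acetylide oxidation route to siloxyalkynes.

Step 13
Reactants: 23 2-(trimethylsilyl)ethyl 2-(ArA-oxy)-4-oxo-3-prenylcyclobut-2-ene-1-carboxylate; 28 (triisopropylsiloxy)acetylene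
Product: 33 2-(trimethylsilyl)ethyl 2-(ArA-oxy)-6-hydroxy-3-prenyl-4-(triisopropylsiloxy)benzoate, via vinylketene 29 (not isolated), via vinylcyclobutenone 30 (not isolated), via dienylketene 31 (not isolated), via cyclohexadienone 32 (not isolated)
Conditions: 28 (2.5 equiv), toluene (0.1 M), 80 °C, argon, sealed tube; 110 °C briefly if 30 persists
Reagents that add atoms: none
Why: Heating opens 23 by 4π electrocyclic cleavage of the bond between the carbonyl carbon and the ester-bearing carbon to vinylketene 29, the ester being expected to rotate outward, away from the ketene carbon, so that its carbonyl cannot close onto the ketene. The ketene C=C bond of 29 and the electron-rich triple bond of 28 then combine in a [2+2] cycloaddition to 30, whose four-membered ring reopens (4π) to dienylketene 31. Ring B is closed by thermal 6π electrocyclization (disrotatory, six-membered carbocycle) of 31 to 32, and enolization to the hydrogen-bonded salicylate 33 makes the sequence irreversible. This is the Danheiser benzannulation of 3-oxy-substituted cyclobutenones with siloxyalkynes, the closest known reaction type; new here are only the aryloxy group on the enol ether carbon and the ester on the ring-opening carbon. The sp3 centres of 23, 30 and 32 are racemic and are erased on aromatization, so no stereocentre has to be controlled. The selectivity needed is regiochemical and rests on polarity: the unsubstituted, nucleophilic carbon of 28 bonds to the ketene carbonyl carbon, which puts the ring hydrogen between the two ring B oxygens and the siloxy carbon next to the prenyl-bearing carbon. The phenol of 33 is tied up by the ortho ester and crowded, which should protect it from acylation by 29, and the excess of 28 keeps the capture of 29 fast. Should silicon end up on the other ring B oxygen through a competing [4+2] mode, the same 35 would result after step 15.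

Step 14
Reactants: 33 2-(trimethylsilyl)ethyl 2-(ArA-oxy)-6-hydroxy-3-prenyl-4-(triisopropylsiloxy)benzoate
Product: 34 2-(trimethylsilyl)ethyl 2-[(5,8-dihydroxy-2,2-dimethyl-7-prenyl-2H-chromen-6-yl)oxy]-6-hydroxy-3-prenyl-4-(triisopropylsiloxy)benzoate
Conditions: HCl (1.25 M in MeOH, 5 equiv), MeOH–THF, degassed, 0 °C → rt
Reagents that add atoms: none
Why: Acid-catalysed acetal exchange of the two aryl methoxymethyl ethers with methanol; cold dilute acid is the usual way to unmask prenylated phenols without closing the chroman, and the aryl silyl ether and the crowded silylethyl ester should be stable to it. The para-dihydroxy ring A of 34 is kept under argon.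

Step 15
Reactants: 34 2-(trimethylsilyl)ethyl 2-[(5,8-dihydroxy-2,2-dimethyl-7-prenyl-2H-chromen-6-yl)oxy]-6-hydroxy-3-prenyl-4-(triisopropylsiloxy)benzoate
Product: 35 2-[(5,8-dihydroxy-2,2-dimethyl-7-prenyl-2H-chromen-6-yl)oxy]-4,6-dihydroxy-3-prenylbenzoic acid
Conditions: Bu4NF (4 equiv), THF, 0 °C → rt, argon; then cold 0.1 M HCl to pH 4; crude acid used at once
Reagents that add atoms: none
Why: Fluoride attacks silicon and not the crowded acyl carbon: the aryl silyl ether is cleaved and the 2-(trimethylsilyl)ethyl ester fragments by β-elimination to carboxylate, ethylene and fluorotrimethylsilane. No heat or strong acid is used, so the electron-rich ortho-hydroxy acid should not decarboxylate.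

Step 16
Reactants: 35 2-[(5,8-dihydroxy-2,2-dimethyl-7-prenyl-2H-chromen-6-yl)oxy]-4,6-dihydroxy-3-prenylbenzoic acid
Product: 36 target depsidone CNP0263700.0
Conditions: EDC·HCl (1.5 equiv), DMAP (0.1 equiv), CH2Cl2–THF (0.002 M), 0 °C → rt, argon
Reagents that add atoms: none
Why: Carbodiimide lactonization (Steglich type) of a 2-(2-hydroxyaryloxy)benzoic acid, the classical way to close the depsidone ring; only the ring A hydroxyl ortho to the ether oxygen can reach the activated carboxyl through a seven-membered transition state, and high dilution suppresses intermolecular acylation of the other three phenols.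

## Compound list

1 | 1,2,4,5-tetramethoxybenzene | COc1cc(OC)c(OC)cc1OC | starting material
2 | prenyl bromide (1-bromo-3-methylbut-2-ene) | CC(C)=CCBr | starting material
3 | 2,3,5,6-tetramethoxyphenyllithium | [Li]c1c(OC)c(OC)cc(OC)c1OC | intermediate
4 | 1,2,4,5-tetramethoxy-3-prenylbenzene | COc1cc(OC)c(OC)c(CC=C(C)C)c1OC | intermediate
5 | 2,3,5,6-tetramethoxy-4-prenylphenyllithium | [Li]c1c(OC)c(OC)c(CC=C(C)C)c(OC)c1OC | intermediate
6 | 1,2,4,5-tetramethoxy-3,6-diprenylbenzene | COc1c(CC=C(C)C)c(OC)c(OC)c(CC=C(C)C)c1OC | intermediate
7 | 2,5-dimethoxy-3,6-diprenylcyclohexa-2,5-diene-1,4-dione | COC1=C(CC=C(C)C)C(=O)C(OC)=C(CC=C(C)C)C1=O | intermediate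
8 | 2,5-dihydroxy-3,6-diprenylcyclohexa-2,5-diene-1,4-dione | OC1=C(CC=C(C)C)C(=O)C(O)=C(CC=C(C)C)C1=O | intermediate
9 | chloromethyl methyl ether | COCCl | starting material
10 | 2,5-bis(methoxymethoxy)-3,6-diprenylcyclohexa-2,5-diene-1,4-dione | COCOC1=C(CC=C(C)C)C(=O)C(OCOC)=C(CC=C(C)C)C1=O | intermediate
11 | 4-hydroxy-3,6-bis(methoxymethoxy)-5-prenyl-2-(3-methylbut-2-en-1-ylidene)cyclohexa-3,5-dien-1-one (ortho-quinone methide, alkylidene geometry not defined) | O=C1C(=CC=C(C)C)C(OCOC)=C(O)C(CC=C(C)C)=C1OCOC | intermediate
12 | 5,8-bis(methoxymethoxy)-2,2-dimethyl-7-prenyl-2H-chromen-6-ol | CC1(C)C=Cc2c(OCOC)c(O)c(CC=C(C)C)c(OCOC)c2O1 | intermediate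
13 | trichloroethylene | ClC=C(Cl)Cl | starting material
14 | dichloroacetylene | ClC#CCl | intermediate
15 | 6-[(E)-1,2-dichloroethenyl]oxy-5,8-bis(methoxymethoxy)-2,2-dimethyl-7-prenyl-2H-chromene | Cl/C=C(/Cl)Oc1c(CC=C(C)C)c(OCOC)c2OC(C)(C)C=Cc2c1OCOC | intermediate
16 | (ArA-oxy)ethynyllithium | [Li]C#COc1c(CC=C(C)C)c(OCOC)c2OC(C)(C)C=Cc2c1OCOC | intermediate
17 | 5,8-bis(methoxymethoxy)-2,2-dimethyl-6-[(5-methylhex-4-en-1-yn-1-yl)oxy]-7-prenyl-2H-chromene | CC(C)=CCC#COc1c(CC=C(C)C)c(OCOC)c2OC(C)(C)C=Cc2c1OCOC | intermediate
18 | 2,2-dimethyl-1,3-dioxane-4,6-dione (Meldrum's acid) | CC1(C)OC(=O)CC(=O)O1 | starting material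
19 | 2-(trimethylsilyl)ethanol | C[Si](C)(C)CCO | starting material
20 | 3-oxo-3-[2-(trimethylsilyl)ethoxy]propanoic acid | C[Si](C)(C)CCOC(=O)CC(=O)O | intermediate
21 | 2-(trimethylsilyl)ethyl 3-chloro-3-oxopropanoate | C[Si](C)(C)CCOC(=O)CC(Cl)=O | intermediate
22 | 2-(trimethylsilyl)ethyl 3-oxoprop-2-enoate (ester-substituted ketene) | C[Si](C)(C)CCOC(=O)C=C=O | intermediate
23 | 2-(trimethylsilyl)ethyl 2-(ArA-oxy)-4-oxo-3-prenylcyclobut-2-ene-1-carboxylate (racemic) | C[Si](C)(C)CCOC(=O)C1C(=O)C(CC=C(C)C)=C1Oc1c(CC=C(C)C)c(OCOC)c2OC(C)(C)C=Cc2c1OCOC | intermediate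
24 | acetylene | C#C | starting material
25 | triisopropylsilyl trifluoromethanesulfonate | CC(C)[Si](OS(=O)(=O)C(F)(F)F)(C(C)C)C(C)C | starting material
26 | lithium acetylide | [Li]C#C | intermediate
27 | lithium ethynolate | [Li]OC#C | intermediate
28 | (triisopropylsiloxy)acetylene | C#CO[Si](C(C)C)(C(C)C)C(C)C | intermediate
29 | 2-(trimethylsilyl)ethyl 3-(ArA-oxy)-5-oxo-4-prenylpenta-2,4-dienoate (vinylketene, olefin geometry not defined) | C[Si](C)(C)CCOC(=O)C=C(Oc1c(CC=C(C)C)c(OCOC)c2OC(C)(C)C=Cc2c1OCOC)C(CC=C(C)C)=C=O | intermediate
30 | 2-(trimethylsilyl)ethyl 3-(ArA-oxy)-3-[4-oxo-1-prenyl-2-(triisopropylsiloxy)cyclobut-2-en-1-yl]prop-2-enoate (racemic, olefin geometry not defined) | C[Si](C)(C)CCOC(=O)C=C(Oc1c(CC=C(C)C)c(OCOC)c2OC(C)(C)C=Cc2c1OCOC)C1(CC=C(C)C)C(=O)C=C1O[Si](C(C)C)(C(C)C)C(C)C | intermediate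
31 | 2-(trimethylsilyl)ethyl 3-(ArA-oxy)-7-oxo-4-prenyl-5-(triisopropylsiloxy)hepta-2,4,6-trienoate (dienylketene, olefin geometry not defined) | C[Si](C)(C)CCOC(=O)C=C(Oc1c(CC=C(C)C)c(OCOC)c2OC(C)(C)C=Cc2c1OCOC)C(CC=C(C)C)=C(O[Si](C(C)C)(C(C)C)C(C)C)C=C=O | intermediate
32 | 2-(trimethylsilyl)ethyl 2-(ArA-oxy)-6-oxo-3-prenyl-4-(triisopropylsiloxy)cyclohexa-2,4-diene-1-carboxylate (racemic) | C[Si](C)(C)CCOC(=O)C1C(=O)C=C(O[Si](C(C)C)(C(C)C)C(C)C)C(CC=C(C)C)=C1Oc1c(CC=C(C)C)c(OCOC)c2OC(C)(C)C=Cc2c1OCOC | intermediate
33 | 2-(trimethylsilyl)ethyl 2-(ArA-oxy)-6-hydroxy-3-prenyl-4-(triisopropylsiloxy)benzoate | C[Si](C)(C)CCOC(=O)c1c(O)cc(O[Si](C(C)C)(C(C)C)C(C)C)c(CC=C(C)C)c1Oc1c(CC=C(C)C)c(OCOC)c2OC(C)(C)C=Cc2c1OCOC | intermediate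
34 | 2-(trimethylsilyl)ethyl 2-[(5,8-dihydroxy-2,2-dimethyl-7-prenyl-2H-chromen-6-yl)oxy]-6-hydroxy-3-prenyl-4-(triisopropylsiloxy)benzoate | C[Si](C)(C)CCOC(=O)c1c(O)cc(O[Si](C(C)C)(C(C)C)C(C)C)c(CC=C(C)C)c1Oc1c(CC=C(C)C)c(O)c2OC(C)(C)C=Cc2c1O | intermediate
35 | 2-[(5,8-dihydroxy-2,2-dimethyl-7-prenyl-2H-chromen-6-yl)oxy]-4,6-dihydroxy-3-prenylbenzoic acid | OC(=O)c1c(O)cc(O)c(CC=C(C)C)c1Oc1c(CC=C(C)C)c(O)c2OC(C)(C)C=Cc2c1O | intermediate
36 | target depsidone CNP0263700.0 (achiral) | CC(C)=CCc1c(O)c2c(c3c1Oc1c(CC=C(C)C)c(O)cc(O)c1C(=O)O3)C=CC(C)(C)O2 | target

## Step count and least certain steps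

Total: 16 steps. Longest linear sequence: 13 steps (steps 1–8, 11, 13–16); steps 9–10 and step 12 are side branches.

**Step 13 (key step).** The ester-stabilized vinylketene 29 may be captured by the alkyne more slowly than simple alkoxy-vinylketenes. During long heating the moisture- and heat-sensitive siloxyalkyne can then be lost, the product phenol can be acylated by 29, or 29 can close onto its own ester carbonyl if the ester rotates inward. The fallback sets out from 23 and returns at 35. It replaces the siloxyalkyne by a thermally robust alkoxyacetylene whose oxygen substituent is also removed by fluoride. Alcohol 19 is converted with KH and trichloroethylene 13 in THF into (E)-1,2-dichlorovinyl 2-(trimethylsilyl)ethyl ether F1. Treatment of F1 with n-BuLi at −78 °C and quenching with methanol gives [2-(trimethylsilyl)ethoxy]acetylene F2. Benzannulation of 23 with a large excess of F2 in toluene at 80 °C should give 2-(trimethylsilyl)ethyl 2-(ArA-oxy)-6-hydroxy-3-prenyl-4-[2-(trimethylsilyl)ethoxy]benzoate F3. HCl in methanol removes the acetals to give the ring A diol F4, and Bu4NF in DMF at 50 °C cleaves both silylethyl groups to 35.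

**Step 11.** The ester-substituted ketene 22 may react through its ester carbonyl as a four-atom partner, dimerize, or acylate the acidic ring carbon of 23. Also, 23 may open below room temperature and capture a second molecule of 17. The fallback sets out from 17 and returns at 33; it takes the ester off the four-membered ring and adds the carboxyl carbon after ring B is aromatic. Ketene (from pyrolysis of acetone) adds to 17 to give 3-(ArA-oxy)-2-prenylcyclobut-2-en-1-one F5, the substrate class on which the benzannulation is established. Heating F5 with 28 gives 3-(ArA-oxy)-4-prenyl-5-(triisopropylsiloxy)phenol F6. Magnesium-mediated ortho-formylation (MgCl2, Et3N, paraformaldehyde) at the position para to the siloxy group gives 2-(ArA-oxy)-6-hydroxy-3-prenyl-4-(triisopropylsiloxy)benzaldehyde F7. Pinnick oxidation (NaClO2, NaH2PO4, 2-methylbut-2-ene) gives the corresponding benzoic acid F8. O-alkylation of the carboxyl with 2-(trimethylsilyl)ethyl 2,2,2-trichloroacetimidate in warm toluene gives 33.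

**Step 8.** Alkylation of the weakly nucleophilic lithium alkynyl ether may be slow, may go partly at the tertiary end of the allyl unit, or may be followed by base-induced isomerization of the skipped enyne; excess n-BuLi may also consume prenyl bromide. The fallback sets out from 15 and returns at 17; it separates anion formation from C–C bond formation. Intermediate 16 is generated as in step 8 and quenched with Bu3SnCl to give tributyl[(ArA-oxy)ethynyl]stannane F9, which can be purified. Stille coupling of F9 with 2 (Pd2(dba)3 as the source of zerovalent palladium, AsPh3, THF, 50 °C) gives 17 under neutral conditions.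

**Step 12.** Lithium acetylide may disproportionate to the insoluble dilithium salt before oxygen transfer, silylation may go partly to carbon, and the volatile, moisture-sensitive 28 may be lost on isolation. The fallback sets out from 23 and returns at 34; it carries a carbon-bound silyl group through the benzannulation. Commercial trimethylsilylacetylene, whose lithium salt is stable, is taken through the same oxygen transfer and O-silylation to 1-(triisopropylsiloxy)-2-(trimethylsilyl)acetylene F10. Benzannulation of 23 with F10 follows the same polarity and should give 2-(trimethylsilyl)ethyl 2-(ArA-oxy)-6-hydroxy-3-prenyl-4-(triisopropylsiloxy)-5-(trimethylsilyl)benzoate F11, with the trimethylsilyl group between the two ring B oxygens. The HCl–methanol treatment of step 14 then removes the acetals and, by ipso-protonation of the very electron-rich position, the aryl silicon, giving 34.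

## Further compounds

F1 | step 13 | (E)-1,2-dichlorovinyl 2-(trimethylsilyl)ethyl ether | Cl/C=C(/Cl)OCC[Si](C)(C)C
F2 | step 13 | [2-(trimethylsilyl)ethoxy]acetylene | C#COCC[Si](C)(C)C
F3 | step 13 | 2-(trimethylsilyl)ethyl 2-(ArA-oxy)-6-hydroxy-3-prenyl-4-[2-(trimethylsilyl)ethoxy]benzoate | C[Si](C)(C)CCOC(=O)c1c(O)cc(OCC[Si](C)(C)C)c(CC=C(C)C)c1Oc1c(CC=C(C)C)c(OCOC)c2OC(C)(C)C=Cc2c1OCOC
F4 | step 13 | 2-(trimethylsilyl)ethyl 2-[(5,8-dihydroxy-2,2-dimethyl-7-prenyl-2H-chromen-6-yl)oxy]-6-hydroxy-3-prenyl-4-[2-(trimethylsilyl)ethoxy]benzoate | C[Si](C)(C)CCOC(=O)c1c(O)cc(OCC[Si](C)(C)C)c(CC=C(C)C)c1Oc1c(CC=C(C)C)c(O)c2OC(C)(C)C=Cc2c1O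
F5 | step 11 | 3-(ArA-oxy)-2-prenylcyclobut-2-en-1-one | CC(C)=CCC3=C(Oc1c(CC=C(C)C)c(OCOC)c2OC(C)(C)C=Cc2c1OCOC)CC3=O
F6 | step 11 | 3-(ArA-oxy)-4-prenyl-5-(triisopropylsiloxy)phenol | Oc1cc(O[Si](C(C)C)(C(C)C)C(C)C)c(CC=C(C)C)c(Oc2c(CC=C(C)C)c(OCOC)c3OC(C)(C)C=Cc3c2OCOC)c1
F7 | step 11 | 2-(ArA-oxy)-6-hydroxy-3-prenyl-4-(triisopropylsiloxy)benzaldehyde | O=Cc1c(O)cc(O[Si](C(C)C)(C(C)C)C(C)C)c(CC=C(C)C)c1Oc1c(CC=C(C)C)c(OCOC)c2OC(C)(C)C=Cc2c1OCOC
F8 | step 11 | 2-(ArA-oxy)-6-hydroxy-3-prenyl-4-(triisopropylsiloxy)benzoic acid | OC(=O)c1c(O)cc(O[Si](C(C)C)(C(C)C)C(C)C)c(CC=C(C)C)c1Oc1c(CC=C(C)C)c(OCOC)c2OC(C)(C)C=Cc2c1OCOC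
F9 | step 8 | tributyl[(ArA-oxy)ethynyl]stannane | CCCC[Sn](CCCC)(CCCC)C#COc1c(CC=C(C)C)c(OCOC)c2OC(C)(C)C=Cc2c1OCOC
F10 | step 12 | 1-(triisopropylsiloxy)-2-(trimethylsilyl)acetylene | CC(C)[Si](OC#C[Si](C)(C)C)(C(C)C)C(C)C
F11 | step 12 | 2-(trimethylsilyl)ethyl 2-(ArA-oxy)-6-hydroxy-3-prenyl-4-(triisopropylsiloxy)-5-(trimethylsilyl)benzoate | C[Si](C)(C)CCOC(=O)c1c(O)c([Si](C)(C)C)c(O[Si](C(C)C)(C(C)C)C(C)C)c(CC=C(C)C)c1Oc1c(CC=C(C)C)c(OCOC)c2OC(C)(C)C=Cc2c1OCOC
A1 | alternative 1 | bis(methoxymethyl) depsidone, product of the carbonylative lactonization | CC(C)=CCc1c(O)c2c(c3c1Oc1c(CC=C(C)C)c(OCOC)cc(OCOC)c1C(=O)O3)C=CC(C)(C)O2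
A2 | alternative 1 | 6-[2-iodo-3,5-bis(methoxymethoxy)-6-prenylphenoxy]-2,2-dimethyl-7-prenyl-2H-chromene-5,8-diol | CC(C)=CCc1c(O)c2OC(C)(C)C=Cc2c(O)c1Oc1c(CC=C(C)C)c(OCOC)cc(OCOC)c1I
A3 | alternative 2 | N,N-diethyl 2-aryloxybenzamide with free ring A hydroxyl, product of the aryne insertion | CC(C)=CCc1c(OCOC)c2c(c(O)c1Oc1c(CC=C(C)C)c(OCOC)cc(OCOC)c1C(=O)N(CC)CC)C=CC(C)(C)O2
A4 | alternative 2 | 6-hydroxy-8-(methoxymethoxy)-2,2-dimethyl-7-prenyl-2H-chromen-5-yl N,N-diethylcarbamate | CC(C)=CCc1c(OCOC)c2OC(C)(C)C=Cc2c(OC(=O)N(CC)CC)c1O
A5 | alternative 2 | 3,5-bis(methoxymethoxy)-6-prenyl-2-(trimethylsilyl)phenyl trifluoromethanesulfonate | CC(C)=CCc1c(OS(=O)(=O)C(F)(F)F)c([Si](C)(C)C)c(OCOC)cc1OCOC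
A6 | alternative 2 | 4,6-bis(methoxymethoxy)-3-prenylbenzyne | CC(C)=CCC1=C(OCOC)C=C(OCOC)C#C1
A7 | alternative 3 | 6-isopropoxy-2,2-dimethyl-7-prenylchroman-5,8-diol, product of the ring expansion | CC(C)=CCc1c(O)c2c(c(O)c1OC(C)C)CCC(C)(C)O2
A8 | alternative 3 | 4-(6,6-dimethyl-5,6-dihydro-4H-pyran-2-yl)-4-hydroxy-2-isopropoxy-3-prenylcyclobut-2-en-1-one (racemic) | CC(C)=CCC1=C(OC(C)C)C(=O)C1(O)C2=CCCC(C)(C)O2
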